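**Retrosynthetic overview**
1. Target ⇐ its C6 silyl dienol ether (kinetic α-face protonation puts the acetate β) ⇐ 6-acetoxy enone ⇐ enone 10 by Mn(OAc)3 acetoxylation.
2. Key C–C bond C8–C17: enone 10 ⇐ diosphenol triflate 9 (C8, the α-carbon of the C7 ketone and normally the enolate donor, used as the acceptor) + MeZnCl.
3. Diosphenol 8 ⇐ 17-nor-8-ketone 6 (SeO2) ⇐ exocyclic 8(17)-alkene 4 (ozonolysis).
4. Alkene 4 ⇐ (−)-sclareol 1 (silylation of C13–OH, dehydration of C8–OH).
5. No ring is formed: rings A and B with C5 and C10, and the C13 carbinol, come intact from sclareol; only C6 is set in the route.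

Assumption: labdane numbering is used; the target is (5S,6S,10S,13R)-6β-acetoxy-13-hydroxylabda-8,14-dien-7-one, and commercial (−)-sclareol is (13R)-labd-14-ene-8α,13-diol.

**Step 1**
Reactants: 1 (−)-sclareol
Product: 4 (13R)-13-(triethylsilyloxy)labda-8(17),14-diene, via 13-O-triethylsilylsclareol 2 (not isolated), via chlorosulfite ester 3 (not isolated)
Conditions: TESOTf (1.05 equiv), 2,6-lutidine, CH2Cl2, −78 °C; then pyridine, SOCl2, −78 → −30 °C; AgNO3–silica to remove the minor 7-ene
Reagents that add atoms: triethylsilyl trifluoromethanesulfonate, CC[Si](CC)(CC)OS(=O)(=O)C(F)(F)F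
Why: Chemoselective O-silylation of the open-chain C13 carbinol (the ring C8–OH, flanked by the axial C17 methyl and the C9 side chain, reacts more slowly) followed by E2 dehydration of the equatorial C8 chlorosulfite, for which only the freely rotating C17 methyl offers an anti-periplanar hydrogen, so the exocyclic alkene predominates; C5, C9, C10 and C13 are untouched.

**Step 2**
Reactants: 4 (13R)-13-(triethylsilyloxy)labda-8(17),14-diene
Product: 6 (13R)-13-(triethylsilyloxy)-17-norlabd-14-en-8-one, via secondary ozonide 5 (not isolated)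
Conditions: O3, CH2Cl2, −78 °C (Sudan Red 7B end point); then Me2S, −78 °C → rt
Reagents that add atoms: ozone, [O-][O+]=O
Why: Chemoselective ozonolysis (Criegee mechanism) of the electron-richer 1,1-disubstituted alkene, the vinyl group being deactivated and shielded by the neighbouring silyloxy-bearing quaternary carbon; C9 keeps its equatorial side chain.

**Step 3**
Reactants: 6 (13R)-13-(triethylsilyloxy)-17-norlabd-14-en-8-one
Product: 8 (13R)-8-hydroxy-13-(triethylsilyloxy)-17-norlabda-8,14-dien-7-one, via 7,8-dione 7 (not isolated)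
Conditions: SeO2 (1.5 equiv), 1,4-dioxane, H2O (2 equiv), 80 °C
Reagents that add atoms: selenium dioxide, O=[Se]=O
Why: Riley oxidation takes the only α-methylene (C7; the α-methine C9 cannot reach the carbonyl stage), and the 7,8-dione settles as the more substituted conjugated enol (diosphenol) across C8–C9, which removes the C9 stereocentre.

**Step 4 (key step)**
Reactants: 8 (13R)-8-hydroxy-13-(triethylsilyloxy)-17-norlabda-8,14-dien-7-one
Product: 10 (13R)-13-(triethylsilyloxy)labda-8,14-dien-7-one, via enol triflate 9 (not isolated)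
Conditions: NaN(SiMe3)2, PhNTf2, THF, −78 → 0 °C; then Pd(PPh3)4 (5 mol %), MeZnCl (2 equiv), THF, 45 °C
Reagents that add atoms: methylzinc chloride, C[Zn]Cl
Why: Enol triflate formation then Negishi cross-coupling, in which zerovalent palladium inserts into the C8–O bond so that C8, the α-carbon of the C7 ketone and by nature a donor (enolate) site, acts as an enolonium-type acceptor toward the nucleophilic methyl of MeZnCl; no stereocentre is involved.

**Step 5**
Reactants: 10 (13R)-13-(triethylsilyloxy)labda-8,14-dien-7-one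
Product: 11 (6R,13R)-6α-acetoxy-13-(triethylsilyloxy)labda-8,14-dien-7-one
Conditions: Mn(OAc)3·2H2O (3 equiv), benzene, reflux (Dean–Stark)
Reagents that add atoms: manganese triacetate dihydrate, [Mn+3].CC(=O)[O-].CC(=O)[O-].CC(=O)[O-].O.O
Why: Mn(OAc)3 α′-acetoxylation of an enone, in which the trivalent manganese enolate gives the C6 radical and acetate is expected to enter from the open α-face (the β-face is blocked by the axial C10 and C4 methyls); whichever C6 epimer forms is corrected in step 6.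

**Step 6**
Reactants: 11 (6R,13R)-6α-acetoxy-13-(triethylsilyloxy)labda-8,14-dien-7-one
Product: 14 (5S,6S,10S,13R)-6β-acetoxy-13-hydroxylabda-8,14-dien-7-one, via silyl dienol ether 12 (not isolated), via 6β-acetate silyl ether 13 (not isolated)
Conditions: TMSCl, LiN(i-Pr)2 (internal quench), THF, −78 °C; then HF·pyridine, THF, −40 → 0 °C
Reagents that add atoms: none
Why: Kinetic α′-deprotonation with in situ silylation gives the cross-conjugated silyl dienol ether and erases the C6 configuration, and protodesilylation by HF·pyridine is a kinetic (Zimmerman-type) protonation from the open α-face, so the acetate ends β (6S) without enolate equilibration or acyl migration; the same reagent then cleaves the tertiary triethylsilyl ether.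

**Compound list**
1 | (−)-sclareol, (13R)-labd-14-ene-8α,13-diol | C=C[C@](C)(O)CC[C@H]1[C@](C)(O)CC[C@H]2C(C)(C)CCC[C@]12C | starting material
2 | 13-O-triethylsilylsclareol, (13R)-13-(triethylsilyloxy)labd-14-en-8α-ol | C=C[C@](C)(O[Si](CC)(CC)CC)CC[C@H]1[C@](C)(O)CC[C@H]2C(C)(C)CCC[C@]12C | intermediate
3 | C8 chlorosulfite ester of 2 | C=C[C@](C)(O[Si](CC)(CC)CC)CC[C@H]1[C@](C)(OS(Cl)=O)CC[C@H]2C(C)(C)CCC[C@]12C | intermediate
4 | (13R)-13-(triethylsilyloxy)labda-8(17),14-diene (13-O-triethylsilylmanool) | C=C[C@](C)(O[Si](CC)(CC)CC)CC[C@H]1C(=C)CC[C@H]2C(C)(C)CCC[C@]12C | intermediate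
5 | secondary ozonide of 4 (spiro-1,2,4-trioxolane at C8, C8 configuration undefined) | C=C[C@](C)(O[Si](CC)(CC)CC)CC[C@H]1C3(OOCO3)CC[C@H]2C(C)(C)CCC[C@]12C | intermediate
6 | (13R)-13-(triethylsilyloxy)-17-norlabd-14-en-8-one (9α-H) | C=C[C@](C)(O[Si](CC)(CC)CC)CC[C@H]1C(=O)CC[C@H]2C(C)(C)CCC[C@]12C | intermediate
7 | (13R)-13-(triethylsilyloxy)-17-norlabd-14-ene-7,8-dione | C=C[C@](C)(O[Si](CC)(CC)CC)CC[C@H]1C(=O)C(=O)C[C@H]2C(C)(C)CCC[C@]12C | intermediate
8 | (13R)-8-hydroxy-13-(triethylsilyloxy)-17-norlabda-8,14-dien-7-one (diosphenol) | C=C[C@](C)(O[Si](CC)(CC)CC)CCC1=C(O)C(=O)C[C@H]2C(C)(C)CCC[C@]12C | intermediate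
9 | (13R)-7-oxo-13-(triethylsilyloxy)-17-norlabda-8,14-dien-8-yl trifluoromethanesulfonate | C=C[C@](C)(O[Si](CC)(CC)CC)CCC1=C(OS(=O)(=O)C(F)(F)F)C(=O)C[C@H]2C(C)(C)CCC[C@]12C | intermediate
10 | (13R)-13-(triethylsilyloxy)labda-8,14-dien-7-one | C=C[C@](C)(O[Si](CC)(CC)CC)CCC1=C(C)C(=O)C[C@H]2C(C)(C)CCC[C@]12C | intermediate
11 | (6R,13R)-6α-acetoxy-13-(triethylsilyloxy)labda-8,14-dien-7-one | C=C[C@](C)(O[Si](CC)(CC)CC)CCC1=C(C)C(=O)[C@H](OC(C)=O)[C@H]2C(C)(C)CCC[C@]12C | intermediate
12 | (13R)-6-acetoxy-7-(trimethylsilyloxy)-13-(triethylsilyloxy)labda-6,8,14-triene | C=C[C@](C)(O[Si](CC)(CC)CC)CCC1=C(C)C(O[Si](C)(C)C)=C(OC(C)=O)[C@H]2C(C)(C)CCC[C@]12C | intermediate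
13 | (6S,13R)-6β-acetoxy-13-(triethylsilyloxy)labda-8,14-dien-7-one | C=C[C@](C)(O[Si](CC)(CC)CC)CCC1=C(C)C(=O)[C@@H](OC(C)=O)[C@H]2C(C)(C)CCC[C@]12C | intermediate
14 | (5S,6S,10S,13R)-6β-acetoxy-13-hydroxylabda-8,14-dien-7-one | C=C[C@](C)(O)CCC1=C(C)C(=O)[C@@H](OC(C)=O)[C@H]2C(C)(C)CCC[C@]12C | target

**Count and risks**
Total step count: 6. Longest linear sequence: 6 (all from sclareol). The three steps most likely to fail are steps 1, 3 and 6.

Step 1 may fail through poor discrimination of the two tertiary hydroxyls or through too much endocyclic alkene. The fallback sets out from 1 and moves the discrimination to an ester pyrolysis. Both hydroxyls are acetylated (AcCl, N,N-dimethylaniline, CH2Cl2) to sclareol diacetate F1. Buffered thermolysis (NaHCO3, DMSO, about 150 °C) is expected to eliminate the strained ring acetate at C8 toward the C17 methyl, giving 13-O-acetylmanool F2. Methanolysis (K2CO3, MeOH) gives manool F3, which is purified on AgNO3–silica and silylated (TESOTf, 2,6-lutidine). The fallback comes back to the route at 4.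

Step 3 may fail because SeO2 can dehydrogenate toward C9–C11 or attack the silyl ether. The fallback sets out from 6 and uses regiodefined enolate chemistry. The kinetic C7 enolate (LiN(i-Pr)2, THF, −78 °C) is hydroxylated with 2-(phenylsulfonyl)-3-phenyloxaziridine to the 7α-hydroxy ketone F4. Dess–Martin periodinane then gives dione 7, which enolises, and the fallback comes back to the route at 8.

Step 6 may fail because the C6 hydrogen of 11 is hindered, or because the acetate migrates before protonation. The fallback sets out from 11 and sets C6 by hydride delivery instead of protonation. Methanolysis (K2CO3, MeOH, 0 °C) gives the 6α-hydroxy enone F5. Dess–Martin periodinane with NaHCO3 gives the 6,7-dione F6, which is used at once because it can enolise toward C5. NaBH4 (MeOH–CH2Cl2, −78 °C) should reduce the non-conjugated C6 carbonyl from the open α-face to the 6β-hydroxy enone F7. Acetylation (Ac2O, DMAP, Et3N) comes back to the route at 13, which HF·pyridine converts to 14 as in step 6.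

**Further compounds**
F1 | step 1 | sclareol diacetate, (13R)-8α,13-diacetoxylabd-14-ene | C=C[C@](C)(OC(C)=O)CC[C@H]1[C@](C)(OC(C)=O)CC[C@H]2C(C)(C)CCC[C@]12C
F2 | step 1 | 13-O-acetylmanool, (13R)-13-acetoxylabda-8(17),14-diene | C=C[C@](C)(OC(C)=O)CC[C@H]1C(=C)CC[C@H]2C(C)(C)CCC[C@]12C
F3 | step 1 | manool, (13R)-labda-8(17),14-dien-13-ol | C=C[C@](C)(O)CC[C@H]1C(=C)CC[C@H]2C(C)(C)CCC[C@]12C
F4 | step 3 | (13R)-7α-hydroxy-13-(triethylsilyloxy)-17-norlabd-14-en-8-one | C=C[C@](C)(O[Si](CC)(CC)CC)CC[C@H]1C(=O)[C@H](O)C[C@H]2C(C)(C)CCC[C@]12C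
F5 | step 6 | (6R,13R)-6α-hydroxy-13-(triethylsilyloxy)labda-8,14-dien-7-one | C=C[C@](C)(O[Si](CC)(CC)CC)CCC1=C(C)C(=O)[C@H](O)[C@H]2C(C)(C)CCC[C@]12C
F6 | step 6 | (13R)-13-(triethylsilyloxy)labda-8,14-diene-6,7-dione | C=C[C@](C)(O[Si](CC)(CC)CC)CCC1=C(C)C(=O)C(=O)[C@H]2C(C)(C)CCC[C@]12C
F7 | step 6 | (6S,13R)-6β-hydroxy-13-(triethylsilyloxy)labda-8,14-dien-7-one | C=C[C@](C)(O[Si](CC)(CC)CC)CCC1=C(C)C(=O)[C@@H](O)[C@H]2C(C)(C)CCC[C@]12C
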